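**Plan**

1. Retrosynthesis: the three O-protecting groups (7-O-allyl, 5-O- and 4'-O-MOM) come off last. The O1–C8a bond of the pyranone (ring C) is then cut, giving a 1-(2-fluoroaryl)-3-aryl-1,3-diketone, and after that C2–C3 (crossed Claisen between an A-ring methyl ketone and a B-ring methyl benzoate).
2. Enabling feature: C8a of ring A carries O1 and is ortho to C4a, which bears the C4 carbonyl. C8a can therefore enter as a C–F carbon activated by that ketone, while O5 and O7 sit meta to it.
3. Ring A is cut at C4a–C4 (aryllithium + Weinreb amide), C8–prenyl (aryllithium/Cu + prenyl bromide) and C7–O (SNAr of the para fluoride), back to 3,5-difluorophenol. Its oxygen becomes O5 and its fluorines become O7 and O1. Ring B is cut at both aryl–prenyl bonds (Stille), back to methyl 3,5-dibromo-4-hydroxybenzoate.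
4. Forward: ring A is built up (steps 1–4), ring B separately (steps 5–6), the halves are joined through C2–C3 (step 7), ring C closes (step 8), and two deprotections follow.
5. Stereochemistry: the target has no stereocentre and no stereogenic double bond. The only selectivity issue is 8- versus 6-prenyl, and it is fixed by construction: O5 is present from the start, so only one fluoride ortho to the ketone ever exists.

Key step: step 8

Remark: epimedonin L is achiral, so the compound as drawn is its only stereoisomer; compounds 1, 3, 9, 11 and the reagents named are taken as commercial.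

**Route**

Step 1
Reactants: 1 3,5-difluorophenol
Product: 2 1,3-difluoro-5-(methoxymethoxy)benzene
Conditions: MOMCl, i-Pr2NEt, CH2Cl2, 0 °C → rt
Reagents that add atoms: chloromethyl methyl ether, COCCl
Why: O-alkylation of the phenoxide with the α-chloro ether (MOM protection) should be clean, and the acetal survives organolithiums and later assists the ortho-lithiation of step 3.

Step 2
Reactants: 2 1,3-difluoro-5-(methoxymethoxy)benzene; 3 prenyl bromide (1-bromo-3-methylbut-2-ene)
Product: 5 1,3-difluoro-5-(methoxymethoxy)-2-(3-methylbut-2-en-1-yl)benzene, via aryllithium 4 (not isolated)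
Conditions: n-BuLi, THF, −78 °C; then CuBr·SMe2 (10 mol %), 3, −78 → 0 °C
Reagents that add atoms: none
Why: Directed ortho-lithiation should remove the most acidic ring proton, the one flanked by both fluorines and para to the acetal (the site at which 3,5-difluoroanisole is metalated), and the copper-assisted allylic substitution of prenyl bromide should occur at its primary carbon (SN2), the low temperature preventing loss of LiF to an aryne.

Step 3
Reactants: 5 1,3-difluoro-5-(methoxymethoxy)-2-(3-methylbut-2-en-1-yl)benzene
Product: 8 1-[2,4-difluoro-6-(methoxymethoxy)-3-(3-methylbut-2-en-1-yl)phenyl]ethan-1-one, via aryllithium 6 (not isolated), via tetrahedral lithium adduct 7 (not isolated)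
Conditions: n-BuLi, THF, −78 °C; MeC(O)N(OMe)Me, −78 → 0 °C; then H2O
Reagents that add atoms: N-methoxy-N-methylacetamide, CC(=O)N(C)OC
Why: The two remaining ring protons are equivalent and each lies between F and OMOM, so directed ortho-metalation is unambiguous and should outrun deprotonation of the benzylic CH2, and acylation with the Weinreb amide stops at chelate 7, which releases the methyl ketone only on work-up (Weinreb ketone synthesis).

Step 4
Reactants: 8 1-[2,4-difluoro-6-(methoxymethoxy)-3-(3-methylbut-2-en-1-yl)phenyl]ethan-1-one; 9 allyl alcohol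
Product: 10 1-[2-fluoro-6-(methoxymethoxy)-3-(3-methylbut-2-en-1-yl)-4-(prop-2-en-1-yloxy)phenyl]ethan-1-one
Conditions: NaH (1.1 equiv) added to allyl alcohol/THF (1:4) at 0 °C, then 8, 0 → 40 °C
Reagents that add atoms: none
Why: Nucleophilic aromatic substitution (SNAr) should take the fluoride para to the acetyl group, because the ortho fluoride is wedged between the acetyl and prenyl groups and gets little sodium-chelation help in the alcoholic medium; the acetal oxygen is meta to both fluorides, the alcohol co-solvent keeps the ketone largely un-enolised, and a misdirected substitution could not lead to an isomeric flavone because it would remove the only fluoride ortho to the ketone.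

Step 5
Reactants: 11 methyl 3,5-dibromo-4-hydroxybenzoate
Product: 12 methyl 3,5-dibromo-4-(methoxymethoxy)benzoate
Conditions: MOMCl, i-Pr2NEt, CH2Cl2, 0 °C → rt
Reagents that add atoms: chloromethyl methyl ether, COCCl
Why: MOM protection of the acidic 2,6-dibromophenol removes the free OH before the palladium step, and the acetal is inert to Pd(0), stannanes, amide bases and carbonate.

Step 6
Reactants: 12 methyl 3,5-dibromo-4-(methoxymethoxy)benzoate
Product: 13 methyl 4-(methoxymethoxy)-3,5-bis(3-methylbut-2-en-1-yl)benzoate
Conditions: tributyl(3-methylbut-2-en-1-yl)stannane (2.5 equiv), Pd(PPh3)4 (10 mol %), DMF, 95 °C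
Reagents that add atoms: tributyl(3-methylbut-2-en-1-yl)stannane, CCCC[Sn](CCCC)(CCCC)CC=C(C)C
Why: In this twofold Stille coupling, oxidative addition into the electron-poor aryl bromide is easy, the prenyl group is expected to be joined through its tin-bearing CH2 (linear prenyl), and the ester and acetal tolerate the neutral conditions.

Step 7
Reactants: 10 1-[2-fluoro-6-(methoxymethoxy)-3-(3-methylbut-2-en-1-yl)-4-(prop-2-en-1-yloxy)phenyl]ethan-1-one; 13 methyl 4-(methoxymethoxy)-3,5-bis(3-methylbut-2-en-1-yl)benzoate
Product: 15 1-[2-fluoro-6-(methoxymethoxy)-3-(3-methylbut-2-en-1-yl)-4-(prop-2-en-1-yloxy)phenyl]-3-[4-(methoxymethoxy)-3,5-bis(3-methylbut-2-en-1-yl)phenyl]propane-1,3-dione, via lithium enolate 14 (not isolated)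
Conditions: LiHMDS (2.5 equiv), THF, −78 °C; then 13, −78 °C → rt; aqueous work-up
Reagents that add atoms: none
Why: In this crossed Claisen condensation the ketone is the only enolisable partner, its lithium enolate 14 attacks the methyl ester, and the excess amide base drives the equilibrium by deprotonating the 1,3-diketone as it forms; as lithium enolates neither 10 nor the product is open to fluoride displacement by the liberated methoxide, and the lithium diketonate should not cyclise in THF at room temperature.

Step 8
Reactants: 15 1-[2-fluoro-6-(methoxymethoxy)-3-(3-methylbut-2-en-1-yl)-4-(prop-2-en-1-yloxy)phenyl]-3-[4-(methoxymethoxy)-3,5-bis(3-methylbut-2-en-1-yl)phenyl]propane-1,3-dione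
Product: 17 7-(allyloxy)-5-(methoxymethoxy)-2-[4-(methoxymethoxy)-3,5-bis(3-methylbut-2-en-1-yl)phenyl]-8-(3-methylbut-2-en-1-yl)-4H-chromen-4-one, via potassium enolate 16 (not isolated)
Conditions: K2CO3 (2 equiv), DMF, 80 °C
Reagents that add atoms: none
Why: Carbonate converts 15 into the chelated Z-enolate 16, whose oxygen on the B-ring side adds to C8a, the fluorine-bearing carbon ortho to the C4 carbonyl, giving a σ-adduct with its charge on C4a and the C4 oxygen, and loss of fluoride restores the arene and forms O1–C8a. This is an intramolecular SNAr (addition–elimination), the known base-mediated cyclisation of 1-(2-fluoroaryl)-1,3-diketones to chromones and flavones. Ring C closes in a 6-endo-trig sense, the oxygen attacking the far end of the C4a=C8a bond of what is in effect a β-fluoro enone, followed by β-elimination of fluoride. No stereocentre is formed. The step needs O- rather than C-cyclisation and attack at C8a only: carbon attack through C3 would give a four-membered ring, and C8a bears the sole fluoride of the ring because O5 came with the starting phenol and the para fluoride was exchanged in step 4, so the 8-prenyl flavone is the only possible ring-closed product. The 5- and 7-alkoxy groups are meta to C8a and lie on nodal positions of the anionic σ-adduct, so they should not cancel the activation by the ketone, and the allyl ether, acetals and prenyl groups are inert to K2CO3 in DMF at this temperature.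

Step 9
Reactants: 17 7-(allyloxy)-5-(methoxymethoxy)-2-[4-(methoxymethoxy)-3,5-bis(3-methylbut-2-en-1-yl)phenyl]-8-(3-methylbut-2-en-1-yl)-4H-chromen-4-one
Product: 18 7-(allyloxy)-5-hydroxy-2-[4-hydroxy-3,5-bis(3-methylbut-2-en-1-yl)phenyl]-8-(3-methylbut-2-en-1-yl)-4H-chromen-4-one
Conditions: 2 M aq HCl, MeOH/THF, 40 °C, stopped as soon as 17 is consumed
Reagents that add atoms: none
Why: Acid-catalysed solvolysis of the two aryl methoxymethyl acetals (standard MOM cleavage, routinely used on prenylated flavonoids) should leave the allyl ether and the flavone untouched, and because O7 is still allylated the 8-prenyl group has no free neighbouring phenol with which to cyclise to a chroman.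

Step 10
Reactants: 18 7-(allyloxy)-5-hydroxy-2-[4-hydroxy-3,5-bis(3-methylbut-2-en-1-yl)phenyl]-8-(3-methylbut-2-en-1-yl)-4H-chromen-4-one
Product: 19 epimedonin L
Conditions: Pd(PPh3)4 (5 mol %), morpholine (5 equiv), THF, rt
Reagents that add atoms: none
Why: In this palladium(0)-catalysed deallylation (Tsuji–Trost type), oxidative addition into the allyl aryl ether gives a π-allyl complex and the stabilised 7-phenoxide, morpholine captures the allyl group, and the C-prenyl groups, which carry no allylic leaving group, and the free phenols should be unaffected.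

**Compound list**

1 | 3,5-difluorophenol | Oc1cc(F)cc(F)c1 | starting material
2 | 1,3-difluoro-5-(methoxymethoxy)benzene | COCOc1cc(F)cc(F)c1 | intermediate
3 | prenyl bromide (1-bromo-3-methylbut-2-ene) | CC(C)=CCBr | starting material
4 | [2,6-difluoro-4-(methoxymethoxy)phenyl]lithium (aryllithium, not isolated) | [Li]c1c(F)cc(OCOC)cc1F | intermediate
5 | 1,3-difluoro-5-(methoxymethoxy)-2-(3-methylbut-2-en-1-yl)benzene | COCOc1cc(F)c(CC=C(C)C)c(F)c1 | intermediate
6 | [2,4-difluoro-6-(methoxymethoxy)-3-(3-methylbut-2-en-1-yl)phenyl]lithium (aryllithium, not isolated) | [Li]c1c(F)c(CC=C(C)C)c(F)cc1OCOC | intermediate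
7 | lithium 1-[2,4-difluoro-6-(methoxymethoxy)-3-(3-methylbut-2-en-1-yl)phenyl]-1-[methoxy(methyl)amino]ethan-1-olate (tetrahedral lithium adduct, racemic, not isolated) | CC(O[Li])(N(C)OC)c1c(F)c(CC=C(C)C)c(F)cc1OCOC | intermediate
8 | 1-[2,4-difluoro-6-(methoxymethoxy)-3-(3-methylbut-2-en-1-yl)phenyl]ethan-1-one | CC(=O)c1c(F)c(CC=C(C)C)c(F)cc1OCOC | intermediate
9 | allyl alcohol (prop-2-en-1-ol) | C=CCO | starting material
10 | 1-[2-fluoro-6-(methoxymethoxy)-3-(3-methylbut-2-en-1-yl)-4-(prop-2-en-1-yloxy)phenyl]ethan-1-one | CC(=O)c1c(F)c(CC=C(C)C)c(OCC=C)cc1OCOC | intermediate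
11 | methyl 3,5-dibromo-4-hydroxybenzoate | COC(=O)c1cc(Br)c(O)c(Br)c1 | starting material
12 | methyl 3,5-dibromo-4-(methoxymethoxy)benzoate | COC(=O)c1cc(Br)c(OCOC)c(Br)c1 | intermediate
13 | methyl 4-(methoxymethoxy)-3,5-bis(3-methylbut-2-en-1-yl)benzoate | COC(=O)c1cc(CC=C(C)C)c(OCOC)c(CC=C(C)C)c1 | intermediate
14 | lithium 1-[2-fluoro-6-(methoxymethoxy)-3-(3-methylbut-2-en-1-yl)-4-(prop-2-en-1-yloxy)phenyl]ethen-1-olate (lithium enolate of 10, not isolated) | C=C(O[Li])c1c(F)c(CC=C(C)C)c(OCC=C)cc1OCOC | intermediate
15 | 1-[2-fluoro-6-(methoxymethoxy)-3-(3-methylbut-2-en-1-yl)-4-(prop-2-en-1-yloxy)phenyl]-3-[4-(methoxymethoxy)-3,5-bis(3-methylbut-2-en-1-yl)phenyl]propane-1,3-dione | C=CCOc1cc(OCOC)c(C(=O)CC(=O)c2cc(CC=C(C)C)c(OCOC)c(CC=C(C)C)c2)c(F)c1CC=C(C)C | intermediate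
16 | potassium (Z)-enolate of 15, O–K on the B-ring side (not isolated) | C=CCOc1cc(OCOC)c(C(=O)/C=C(\O[K])c2cc(CC=C(C)C)c(OCOC)c(CC=C(C)C)c2)c(F)c1CC=C(C)C | intermediate
17 | 7-(allyloxy)-5-(methoxymethoxy)-2-[4-(methoxymethoxy)-3,5-bis(3-methylbut-2-en-1-yl)phenyl]-8-(3-methylbut-2-en-1-yl)-4H-chromen-4-one | C=CCOc1cc(OCOC)c2c(=O)cc(-c3cc(CC=C(C)C)c(OCOC)c(CC=C(C)C)c3)oc2c1CC=C(C)C | intermediate
18 | 7-(allyloxy)-5-hydroxy-2-[4-hydroxy-3,5-bis(3-methylbut-2-en-1-yl)phenyl]-8-(3-methylbut-2-en-1-yl)-4H-chromen-4-one | C=CCOc1cc(O)c2c(=O)cc(-c3cc(CC=C(C)C)c(O)c(CC=C(C)C)c3)oc2c1CC=C(C)C | intermediate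
19 | epimedonin L, 5,7-dihydroxy-2-[4-hydroxy-3,5-bis(3-methylbut-2-en-1-yl)phenyl]-8-(3-methylbut-2-en-1-yl)-4H-chromen-4-one | CC(C)=CCc1cc(-c2cc(=O)c3c(O)cc(O)c(CC=C(C)C)c3o2)cc(CC=C(C)C)c1O | target

**Step count**

Total: 10 steps. Longest linear sequence: 8 steps (steps 1, 2, 3, 4, 7, 8, 9, 10 from 3,5-difluorophenol).

**Steps most likely to fail**

Step 4. Alkoxide attack at the ortho fluoride may compete with para attack, and reversible enolisation of the methyl ketone by the alkoxide may switch off the activation, so that the substitution stalls or over-reacts on warming. The fallback moves the substitution to the aldehyde oxidation level, where the activating group is coplanar, stronger and not enolisable. Setting out from 5, the aryllithium 6 is generated as in step 3 and quenched with DMF to give 2,4-difluoro-6-(methoxymethoxy)-3-(3-methylbut-2-en-1-yl)benzaldehyde F1. Sodium allyloxide in DMF at 0 °C should then replace the para fluoride to give 2-fluoro-6-(methoxymethoxy)-3-(3-methylbut-2-en-1-yl)-4-(prop-2-en-1-yloxy)benzaldehyde F2. Addition of MeMgBr gives racemic 1-[2-fluoro-6-(methoxymethoxy)-3-(3-methylbut-2-en-1-yl)-4-(prop-2-en-1-yloxy)phenyl]ethan-1-ol F3, and Dess–Martin oxidation returns to the route at ketone 10.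

Step 7. Acyl transfer from the electron-rich, meta-dialkylated benzoate to the lithium enolate may be slow, so that proton exchange, retro-Claisen cleavage by methoxide or premature ring closure erode the diketone. The fallback raises the acyl donor to the acid chloride level. From 13, LiOH in THF/MeOH/H2O followed by acidification to pH 4 with citric acid gives 4-(methoxymethoxy)-3,5-bis(3-methylbut-2-en-1-yl)benzoic acid F4. 1-Chloro-N,N,2-trimethylprop-1-en-1-amine in CH2Cl2 converts it, without free HCl, into 4-(methoxymethoxy)-3,5-bis(3-methylbut-2-en-1-yl)benzoyl chloride F5. This is added at −78 °C to the lithium enolate 14, prepared from 10 with 2.2 equiv of LiHMDS, and C-acylation returns to the route at diketone 15.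

Step 6. Coupling through the γ-carbon of the prenyl stannane (giving 1,1-dimethylallyl isomers), or stalling after the first coupling next to the ortho acetal, may give mixtures that are hard to separate. The fallback separates the aryl–carbon coupling from the construction of the trisubstituted alkene. From 12, twofold Stille coupling with allyltributylstannane, which has no regiochemical ambiguity, gives methyl 4-(methoxymethoxy)-3,5-di(prop-2-en-1-yl)benzoate F6. Olefin cross-metathesis with excess 2-methylbut-2-ene (second-generation ruthenium benzylidene catalyst, CH2Cl2, 40 °C) then converts both allyl groups into prenyl groups and returns to the route at 13.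

**Further compounds**

F1 | step 4 | 2,4-difluoro-6-(methoxymethoxy)-3-(3-methylbut-2-en-1-yl)benzaldehyde | O=Cc1c(F)c(CC=C(C)C)c(F)cc1OCOC
F2 | step 4 | 2-fluoro-6-(methoxymethoxy)-3-(3-methylbut-2-en-1-yl)-4-(prop-2-en-1-yloxy)benzaldehyde | O=Cc1c(F)c(CC=C(C)C)c(OCC=C)cc1OCOC
F3 | step 4 | 1-[2-fluoro-6-(methoxymethoxy)-3-(3-methylbut-2-en-1-yl)-4-(prop-2-en-1-yloxy)phenyl]ethan-1-ol (racemic) | CC(O)c1c(F)c(CC=C(C)C)c(OCC=C)cc1OCOC
F4 | step 7 | 4-(methoxymethoxy)-3,5-bis(3-methylbut-2-en-1-yl)benzoic acid | COCOc1c(CC=C(C)C)cc(C(=O)O)cc1CC=C(C)C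
F5 | step 7 | 4-(methoxymethoxy)-3,5-bis(3-methylbut-2-en-1-yl)benzoyl chloride | COCOc1c(CC=C(C)C)cc(C(=O)Cl)cc1CC=C(C)C
F6 | step 6 | methyl 4-(methoxymethoxy)-3,5-di(prop-2-en-1-yl)benzoate | COC(=O)c1cc(CC=C)c(OCOC)c(CC=C)c1
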